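The route rests on cutting the C2′–C3′ bond of the heptamethylene chain at C6 of the 2,4-dihydroxybenzoate ring (C1′ is benzylic). This unfunctionalised CH2–CH2 link sits β,γ to that ring, so it can be born as an olefin: cross-metathesis of a 6-allyl benzoate, already esterified with the complete arylundecanol half, with (S)-dec-9-en-4-yl acetate joins the two halves in one operation. The precursor carries three benzyl ethers and the sulfate as its trichloroethyl diester; one final hydrogenation then saturates the new C2′=C3′ olefin and unmasks everything. Both stereocentres derive from the enantiomeric 2-propyloxiranes, one with retention and one by Mitsunobu inversion.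

Key step: step 11

Assumption: the aryl sulfate is written as the neutral hydrogen sulfate of the target SMILES; step 12 would deliver it as the ammonium salt, and a brief pass through an H+ resin counts as work-up. Metathesis products are drawn as E isomers; the geometry is erased in step 12.

Step 1
Reactants: 1 (S)-2-propyloxirane; 2 5-bromopent-1-ene
Product: 4 (S)-dec-9-en-4-ol, via pent-4-en-1-ylmagnesium bromide 3 (not isolated)
Conditions: Mg, THF, rt; then 1, CuI (10 mol%), THF, −40 → 0 °C; aq. NH4Cl
Reagents that add atoms: none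
Why: Copper-catalysed Grignard opening of a terminal epoxide occurs at the unsubstituted CH2, so the C–O stereocentre of 1 is untouched and enters 4 as (S), the future acetate-bearing centre.

Step 2
Reactants: 4 (S)-dec-9-en-4-ol
Product: 5 (S)-dec-9-en-4-yl acetate
Conditions: Ac2O, pyridine, DMAP (cat.), CH2Cl2, 0 °C → rt
Reagents that add atoms: acetic anhydride, CC(=O)OC(C)=O
Why: DMAP-catalysed O-acetylation of a secondary alcohol, with retention at C4 because the C–O bond is not broken.

Step 3
Reactants: 6 (R)-2-propyloxirane; 7 6-bromohex-1-ene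
Product: 9 (R)-undec-10-en-4-ol, via hex-5-en-1-ylmagnesium bromide 8 (not isolated)
Conditions: Mg, THF, rt; then 6, CuI (10 mol%), THF, −40 → 0 °C; aq. NH4Cl
Reagents that add atoms: none
Why: The same copper-catalysed terminal epoxide opening; the (R) centre is deliberately opposite to the target because step 9 inverts it.

Step 4
Reactants: 10 5-bromobenzene-1,3-diol (5-bromoresorcinol)
Product: 11 3-(benzyloxy)-5-bromophenol
Conditions: BnBr (1.0 equiv), K2CO3 (1.1 equiv), acetone, reflux
Reagents that add atoms: benzyl bromide, BrCc1ccccc1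
Why: Williamson mono-O-benzylation of a symmetric resorcinol with limiting benzyl bromide, a statistical desymmetrisation on a cheap starting material from which diol and bis-ether should be separable and recyclable.

Step 5
Reactants: 9 (R)-undec-10-en-4-ol; 11 3-(benzyloxy)-5-bromophenol
Product: 13 (R)-11-[3-(benzyloxy)-5-hydroxyphenyl]undecan-4-ol, via bis(9-BBN) adduct 12 (not isolated)
Conditions: 9-BBN (2.2 equiv), THF, 0 °C → rt; then 11, Pd(dppf)Cl2 (5 mol%), aq. K3PO4, THF/DMF, 60 °C
Reagents that add atoms: none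
Why: Anti-Markovnikov hydroboration of the terminal alkene followed by B-alkyl Suzuki–Miyaura coupling with the aryl bromide gives the saturated seven-carbon tether directly; the second equivalent of borane caps the hydroxyl as a borinate that is hydrolysed on work-up, and the remote stereocentre is untouched.

Step 6
Reactants: 14 3,5-bis(benzyloxy)benzyl bromide
Product: 15 1-allyl-3,5-bis(benzyloxy)benzene
Conditions: CH2=CHMgBr (1.5 equiv), CuI (10 mol%), 2,2′-bipyridyl (10 mol%), THF, −20 → 0 °C
Reagents that add atoms: vinylmagnesium bromide, C=C[Mg]Br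
Why: Copper-catalysed (Kochi-type) coupling of a benzylic bromide with a vinyl Grignard reagent gives the allylarene, and aryl benzyl ethers are inert to it.

Step 7
Reactants: 15 1-allyl-3,5-bis(benzyloxy)benzene
Product: 17 2-allyl-4,6-bis(benzyloxy)benzaldehyde, via aryliminium chloride 16 (not isolated)
Conditions: POCl3, DMF, 0 → 70 °C; then aq. NaOAc
Reagents that add atoms: N,N-dimethylformamide, CN(C)C=O; water, O
Why: Vilsmeier–Haack formylation of a 3,5-dialkoxy-alkylbenzene should occur para to one benzyloxy group and ortho to the other (next to the allyl group, as with orcinol ethers) and not at the hindered position between the two ethers; the iminium salt is hydrolysed on work-up.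

Step 8
Reactants: 17 2-allyl-4,6-bis(benzyloxy)benzaldehyde
Product: 18 2-allyl-4,6-bis(benzyloxy)benzoic acid
Conditions: NaClO2, NaH2PO4, 2-methyl-2-butene (excess), t-BuOH/THF/H2O, 0 °C → rt
Reagents that add atoms: sodium chlorite, [Na+].[O-]Cl=O
Why: Pinnick oxidation converts the hindered, electron-rich aldehyde into the acid, with 2-methyl-2-butene scavenging HOCl so that neither the allyl group nor the ring is chlorinated.

Step 9
Reactants: 18 2-allyl-4,6-bis(benzyloxy)benzoic acid; 13 (R)-11-[3-(benzyloxy)-5-hydroxyphenyl]undecan-4-ol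
Product: 19 (S)-11-[3-(benzyloxy)-5-hydroxyphenyl]undecan-4-yl 2-allyl-4,6-bis(benzyloxy)benzoate
Conditions: 18 (1.3 equiv), PPh3, DIAD, THF, 0 °C → rt
Reagents that add atoms: none
Why: Mitsunobu esterification, the usual way to esterify 2,6-disubstituted benzoic acids: the carboxylate attacks the alkoxyphosphonium at C4 by SN2, so the (R) carbinol becomes the (S) ester, while the far less acidic phenol stays protonated and should not be alkylated as long as acid is present.

Step 10
Reactants: 19 (S)-11-[3-(benzyloxy)-5-hydroxyphenyl]undecan-4-yl 2-allyl-4,6-bis(benzyloxy)benzoate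
Product: 20 (S)-11-{3-(benzyloxy)-5-[(2,2,2-trichloroethoxy)sulfonyloxy]phenyl}undecan-4-yl 2-allyl-4,6-bis(benzyloxy)benzoate
Conditions: Cl3CCH2OSO2Cl, Et3N, DMAP, THF, 0 °C → rt
Reagents that add atoms: 2,2,2-trichloroethyl chlorosulfate, ClS(=O)(=O)OCC(Cl)(Cl)Cl
Why: O-Sulfurylation of the only free hydroxyl gives the aryl trichloroethyl sulfate diester, a neutral masked sulfate that tolerates ruthenium carbenes and is released reductively at the end.

Step 11
Reactants: 20 (S)-11-{3-(benzyloxy)-5-[(2,2,2-trichloroethoxy)sulfonyloxy]phenyl}undecan-4-yl 2-allyl-4,6-bis(benzyloxy)benzoate; 5 (S)-dec-9-en-4-yl acetate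
Product: 21 (S)-11-{3-(benzyloxy)-5-[(2,2,2-trichloroethoxy)sulfonyloxy]phenyl}undecan-4-yl 2-[(S,E)-8-acetoxyundec-2-en-1-yl]-4,6-bis(benzyloxy)benzoate (E drawn, E/Z mixture expected)
Conditions: 5 (4 equiv), Hoveyda–Grubbs II (5 mol%), 1,4-benzoquinone (10 mol%), CH2Cl2, 40 °C
Reagents that add atoms: none
Why: Ruthenium-alkylidene olefin cross-metathesis (Chauvin cycle of [2+2] cycloaddition and cycloreversion through ruthenacyclobutanes) exchanges the two terminal =CH2 groups for ethylene, whose loss drives the reaction, and so creates the C2′=C3′ bond between the allyl CH of 20 and the alkene CH of 5. The closest known reaction type is the cross-metathesis of allylarenes with unhindered terminal alkenes, both type I olefins. The step closes no ring and creates no stereocentre; the two existing stereocentres are at least four atoms from any reacting carbon and are untouched, and the E/Z ratio is irrelevant because step 12 saturates the olefin. The selectivity needed is cross- over homo-coupling, which the fourfold excess of the small partner 5 should secure (its homodimer stays a competent partner by secondary metathesis) while the bulky 20 dimerises slowly. Chemoselectivity is built into the substrate, since these are the only two olefins present and the benzyl ethers, hindered benzoate, acetate and trichloroethyl sulfate do not react with the catalyst; benzoquinone quenches Ru–H species that would move the allyl double bond into conjugation with the ring.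

Step 12
Reactants: 21 (S)-11-{3-(benzyloxy)-5-[(2,2,2-trichloroethoxy)sulfonyloxy]phenyl}undecan-4-yl 2-[(S,E)-8-acetoxyundec-2-en-1-yl]-4,6-bis(benzyloxy)benzoate
Product: 22 Integracin D
Conditions: H2 (1 atm), 10% Pd/C, HCO2NH4, MeOH/THF, rt; H+ resin work-up
Reagents that add atoms: none
Why: Catalytic hydrogenation saturates the C2′=C3′ olefin and hydrogenolyses the three aryl benzyl ethers while Pd/formate reductively fragments the trichloroethyl group to release the aryl sulfate monoester, under neutral conditions that should leave the secondary acetate, the salicylate-type ester, the aryl sulfate and both stereocentres untouched.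

Compound list
1 | (S)-2-propyloxirane | CCC[C@H]1CO1 | starting material
2 | 5-bromopent-1-ene | C=CCCCBr | starting material
3 | pent-4-en-1-ylmagnesium bromide | C=CCCC[Mg]Br | intermediate
4 | (S)-dec-9-en-4-ol | CCC[C@H](O)CCCCC=C | intermediate
5 | (S)-dec-9-en-4-yl acetate | CCC[C@H](OC(C)=O)CCCCC=C | intermediate
6 | (R)-2-propyloxirane | CCC[C@@H]1CO1 | starting material
7 | 6-bromohex-1-ene | C=CCCCCBr | starting material
8 | hex-5-en-1-ylmagnesium bromide | C=CCCCC[Mg]Br | intermediate
9 | (R)-undec-10-en-4-ol | CCC[C@@H](O)CCCCCC=C | intermediate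
10 | 5-bromobenzene-1,3-diol | Oc1cc(O)cc(Br)c1 | starting material
11 | 3-(benzyloxy)-5-bromophenol | Oc1cc(Br)cc(OCc2ccccc2)c1 | intermediate
12 | 9-{(R)-8-[(9-borabicyclo[3.3.1]nonan-9-yl)oxy]undecyl}-9-borabicyclo[3.3.1]nonane (bis(9-BBN) adduct of 9) | CCC[C@@H](OB1C2CCCC1CCC2)CCCCCCCB1C2CCCC1CCC2 | intermediate
13 | (R)-11-[3-(benzyloxy)-5-hydroxyphenyl]undecan-4-ol | CCC[C@@H](O)CCCCCCCc1cc(O)cc(OCc2ccccc2)c1 | intermediate
14 | 3,5-bis(benzyloxy)benzyl bromide | BrCc1cc(OCc2ccccc2)cc(OCc2ccccc2)c1 | starting material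
15 | 1-allyl-3,5-bis(benzyloxy)benzene | C=CCc1cc(OCc2ccccc2)cc(OCc2ccccc2)c1 | intermediate
16 | N-{[2-allyl-4,6-bis(benzyloxy)phenyl]methylidene}-N-methylmethanaminium chloride | C=CCc1cc(OCc2ccccc2)cc(OCc2ccccc2)c1C=[N+](C)C.[Cl-] | intermediate
17 | 2-allyl-4,6-bis(benzyloxy)benzaldehyde | C=CCc1cc(OCc2ccccc2)cc(OCc2ccccc2)c1C=O | intermediate
18 | 2-allyl-4,6-bis(benzyloxy)benzoic acid | C=CCc1cc(OCc2ccccc2)cc(OCc2ccccc2)c1C(=O)O | intermediate
19 | (S)-11-[3-(benzyloxy)-5-hydroxyphenyl]undecan-4-yl 2-allyl-4,6-bis(benzyloxy)benzoate | C=CCc1cc(OCc2ccccc2)cc(OCc2ccccc2)c1C(=O)O[C@@H](CCC)CCCCCCCc1cc(O)cc(OCc2ccccc2)c1 | intermediate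
20 | (S)-11-{3-(benzyloxy)-5-[(2,2,2-trichloroethoxy)sulfonyloxy]phenyl}undecan-4-yl 2-allyl-4,6-bis(benzyloxy)benzoate | C=CCc1cc(OCc2ccccc2)cc(OCc2ccccc2)c1C(=O)O[C@@H](CCC)CCCCCCCc1cc(OCc2ccccc2)cc(OS(=O)(=O)OCC(Cl)(Cl)Cl)c1 | intermediate
21 | (S)-11-{3-(benzyloxy)-5-[(2,2,2-trichloroethoxy)sulfonyloxy]phenyl}undecan-4-yl 2-[(S,E)-8-acetoxyundec-2-en-1-yl]-4,6-bis(benzyloxy)benzoate | CCC[C@H](OC(C)=O)CCCC/C=C/Cc1cc(OCc2ccccc2)cc(OCc2ccccc2)c1C(=O)O[C@@H](CCC)CCCCCCCc1cc(OCc2ccccc2)cc(OS(=O)(=O)OCC(Cl)(Cl)Cl)c1 | intermediate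
22 | Integracin D | CCC[C@@H](CCCCCCCc1cc(O)cc(O)c1C(=O)O[C@@H](CCC)CCCCCCCc1cc(O)cc(OS(=O)(=O)O)c1)OC(C)=O | target

Total step count: 12
Longest linear sequence: 7 steps (steps 6, 7, 8, 9, 10, 11, 12, from 14)

Steps most likely to fail

Step 11. The excess partner may homodimerise faster than it crosses, the allyl group of 20 may migrate into conjugation with the ring, and turnover may be slow because the alkylidene sits next to the ortho ester on a precious late intermediate. Fallback: move the metathesis to the unhindered allylarene, setting out from 15 (with 5 and 13) and returning at 21. Cross-metathesis of 15 with 5 under the step-11 conditions should give (S,E)-11-[3,5-bis(benzyloxy)phenyl]undec-9-en-4-yl acetate F1. Vilsmeier–Haack formylation then passes through the aryliminium chloride F2 to (S,E)-11-[3,5-bis(benzyloxy)-2-formylphenyl]undec-9-en-4-yl acetate F3. Pinnick oxidation gives 2-[(S,E)-8-acetoxyundec-2-en-1-yl]-4,6-bis(benzyloxy)benzoic acid F4. Mitsunobu esterification with 13 gives (S)-11-[3-(benzyloxy)-5-hydroxyphenyl]undecan-4-yl 2-[(S,E)-8-acetoxyundec-2-en-1-yl]-4,6-bis(benzyloxy)benzoate F5, and trichloroethyl sulfurylation of its phenol as in step 10 gives 21.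

Step 9. The free phenol of 13 may be O-alkylated by the activated alcohol, and the alkoxyphosphonium may eliminate to alkenes if the hindered carboxylate attacks slowly. Fallback: mask the phenol first, setting out from 13 and returning at 20. Phenol-selective sulfurylation with Cl3CCH2OSO2Cl and Et3N (no DMAP, −20 °C; the hindered secondary alcohol should react far more slowly) gives 3-(benzyloxy)-5-[(R)-8-hydroxyundecyl]phenyl 2,2,2-trichloroethyl sulfate F6. Mitsunobu esterification of F6 with 18 then gives 20 directly, with no competing nucleophile.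

Step 12. The three reductions may lose synchrony: chloride and ammonia released in the trichloroethyl cleavage may poison the palladium so that debenzylation or olefin saturation stalls, and long exposure to the ammonium salt may cleave the acetate. Fallback: separate the two tasks, setting out from 21 and returning at 22. Zinc dust with HCO2NH4 in MeOH removes only the trichloroethyl group and gives (S)-11-[3-(benzyloxy)-5-(sulfooxy)phenyl]undecan-4-yl 2-[(S,E)-8-acetoxyundec-2-en-1-yl]-4,6-bis(benzyloxy)benzoate F7 (as its ammonium salt). Plain hydrogenation (H2, Pd/C, MeOH/EtOAc) then saturates the olefin and removes the benzyl ethers to give 22.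

Further compounds
F1 | step 11 | (S,E)-11-[3,5-bis(benzyloxy)phenyl]undec-9-en-4-yl acetate | CCC[C@H](OC(C)=O)CCCC/C=C/Cc1cc(OCc2ccccc2)cc(OCc2ccccc2)c1
F2 | step 11 | N-({2-[(S,E)-8-acetoxyundec-2-en-1-yl]-4,6-bis(benzyloxy)phenyl}methylidene)-N-methylmethanaminium chloride | CCC[C@H](OC(C)=O)CCCC/C=C/Cc1cc(OCc2ccccc2)cc(OCc2ccccc2)c1C=[N+](C)C.[Cl-]
F3 | step 11 | (S,E)-11-[3,5-bis(benzyloxy)-2-formylphenyl]undec-9-en-4-yl acetate | CCC[C@H](OC(C)=O)CCCC/C=C/Cc1cc(OCc2ccccc2)cc(OCc2ccccc2)c1C=O
F4 | step 11 | 2-[(S,E)-8-acetoxyundec-2-en-1-yl]-4,6-bis(benzyloxy)benzoic acid | CCC[C@H](OC(C)=O)CCCC/C=C/Cc1cc(OCc2ccccc2)cc(OCc2ccccc2)c1C(=O)O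
F5 | step 11 | (S)-11-[3-(benzyloxy)-5-hydroxyphenyl]undecan-4-yl 2-[(S,E)-8-acetoxyundec-2-en-1-yl]-4,6-bis(benzyloxy)benzoate | CCC[C@H](OC(C)=O)CCCC/C=C/Cc1cc(OCc2ccccc2)cc(OCc2ccccc2)c1C(=O)O[C@@H](CCC)CCCCCCCc1cc(O)cc(OCc2ccccc2)c1
F6 | step 9 | 3-(benzyloxy)-5-[(R)-8-hydroxyundecyl]phenyl 2,2,2-trichloroethyl sulfate | CCC[C@@H](O)CCCCCCCc1cc(OCc2ccccc2)cc(OS(=O)(=O)OCC(Cl)(Cl)Cl)c1
F7 | step 12 | (S)-11-[3-(benzyloxy)-5-(sulfooxy)phenyl]undecan-4-yl 2-[(S,E)-8-acetoxyundec-2-en-1-yl]-4,6-bis(benzyloxy)benzoate | CCC[C@H](OC(C)=O)CCCC/C=C/Cc1cc(OCc2ccccc2)cc(OCc2ccccc2)c1C(=O)O[C@@H](CCC)CCCCCCCc1cc(OCc2ccccc2)cc(OS(=O)(=O)O)c1
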